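**Retrosynthetic overview**
1. The pyran ring is closed last. C1–H and the C2 methyl come from reductive opening of an aryloxycyclopropane made from a 4H-chromene. The C6–H face of the cyclopentene is the open one, so C1′ is bonded first and the methyl carbon is added second, from that face.
2. The 4H-chromene comes from an o-quinone methide [4+2] (C1′–C2 and O–C1 bonds) between isovaleraldehyde, 2,4,6-trihydroxyisophthalaldehyde and the enol acetate of the spiro ketone.
3. The spiro[4.5]decene comes from an organocatalytic Diels–Alder of acrolein with a semicyclic triene, which sets C5 and C10; the formyl group is then reduced to the C10 methyl.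
4. The triene comes from cyclopentanone and 2-isopropylacrolein by aldol condensation (E alkene) and enol acetylation.
5. Ring order: cyclopentane (bought), then cyclohexene (Diels–Alder), then pyran (hetero-Diels–Alder).

Assumption: 2-isopropylacrolein and 2,4,6-trihydroxyisophthalaldehyde are bought; locants are spiro[4.5]decane C1–C10 (C1 bears O, C2 bears the angular methyl, C5 spiro, C10 bears CH3) and C1′ for the benzylic CH(isobutyl).

**Step 1**
Reactants: 1 cyclopentanone; 2 2-isopropylacrolein (3-methyl-2-methylidenebutanal)
Product: 6 (E)-2-(3-methyl-2-methylidenebutylidene)cyclopentan-1-one, via lithium enolate 3 (not isolated), via lithium aldolate 4 (not isolated), via mesylate 5 (not isolated)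
Conditions: LDA, THF, −78 °C; 2, −78 °C; MsCl, Et3N, −78 → 40 °C
Reagents that add atoms: none
Why: Directed aldol (kinetic lithium enolate, 1,2-addition to the enal) followed by E1cB loss of mesylate gives the thermodynamically preferred E-alkylidene ketone, which erases the two transient, uncontrolled aldol centres in the same flask.

**Step 2**
Reactants: 6 (E)-2-(3-methyl-2-methylidenebutylidene)cyclopentan-1-one
Product: 8 (E)-5-(3-methyl-2-methylidenebutylidene)cyclopent-1-en-1-yl acetate, via lithium dienolate 7 (not isolated)
Conditions: LiHMDS, THF, −78 °C; Ac2O, −78 → 0 °C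
Reagents that add atoms: acetic anhydride CC(=O)OC(C)=O
Why: Only C2 carries acidic hydrogens, so kinetic deprotonation and O-acetylation (House enol acetate synthesis) replace the diene-deactivating carbonyl by a weakly nucleophilic enol ester without touching the E geometry; no stereocentre is formed.

**Step 3**
Reactants: 8 (E)-5-(3-methyl-2-methylidenebutylidene)cyclopent-1-en-1-yl acetate; 9 acrolein
Product: 10 (5S,10R)-10-formyl-7-isopropylspiro[4.5]deca-1,6-dien-1-yl acetate
Conditions: 9 (3 equiv), (2S,5S)-5-benzyl-2-tert-butyl-3-methylimidazolidin-4-one·TFA (20 mol %), MeNO2/H2O 95:5, −10 °C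
Reagents that add atoms: none
Why: Proposed new method: iminium-catalysed Diels–Alder of acrolein with a semicyclic diene whose reacting terminus (C5) is fully substituted, so that a spiro quaternary stereocentre is formed; the closest known reaction is the imidazolidinone-catalysed acrolein Diels–Alder with 1- and 2-substituted acyclic dienes. The LUMO-lowered iminium is attacked first by the unhindered C8 terminus (developing allyl cation stabilised at C7 and at C5 by the cross-conjugated acetoxyvinyl group), which fixes the regiochemistry with CHO on C10; the benzyl group of the (5S) catalyst shields the Re face so the diene adds to the Si face of the α-carbon (10R); endo approach is enforced because an exo iminium would sit between both C5 substituents, and with the E diene (C1 outside) this places CHO cis to C1 (5S).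

**Step 4**
Reactants: 10 (5S,10R)-10-formyl-7-isopropylspiro[4.5]deca-1,6-dien-1-yl acetate
Product: 12 (5R,10R)-7-isopropyl-10-methylspiro[4.5]deca-1,6-dien-1-yl acetate, via tosylhydrazone 11 (not isolated)
Conditions: TsNHNH2, EtOH, rt; evaporate; catecholborane, CHCl3, 0 °C; NaOAc·3H2O, reflux
Reagents that add atoms: none
Why: Kabalka reduction (hydroboration of the C=N bond, acetate-induced loss of sulfinate, N2 extrusion from the alkyldiazene) turns CHO into CH3 under conditions that leave the enol acetate, both alkenes and the C10 centre untouched (the descriptor at C5 changes only through CIP priorities).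

**Step 5**
Reactants: 12 (5R,10R)-7-isopropyl-10-methylspiro[4.5]deca-1,6-dien-1-yl acetate; 13 isovaleraldehyde; 14 2,4,6-trihydroxyisophthalaldehyde
Product: 17 (1′R,5R,10R)-4H-chromene (6,8-diformyl-5,7-dihydroxy-4-isobutyl-4H-chromene fused through its C2=C3 bond to C1=C2 of the spiro terpene), via quinone methide 15 (not isolated), via acetoxychroman cycloadduct 16 (not isolated)
Conditions: 12 (1.5 equiv), 13 (1.2 equiv), 14 (1.0 equiv), NaOAc, AcOH, 80 °C
Reagents that add atoms: none
Why: Knoevenagel condensation gives the o-quinone methide, which undergoes inverse-demand hetero-Diels–Alder with the enol acetate (electrophilic C1′ to C2, O to C1) and then loses AcOH to the enol ether; C1′ is set because the quinone methide adds to the less hindered C6–H face of the cyclopentene (the other face is blocked by the C10 methyl) with the acetoxy group endo and the bulky spiro ring exo, which leaves the isobutyl group on the C10 face of the planar chromene.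

**Step 6**
Reactants: 17 (1′R,5R,10R)-4H-chromene
Product: 18 (1′R,1R,2R,5R,10R)-1,2-methano-chroman (cyclopropane across C1–C2 with its CH2 on the C6–H face)
Conditions: Et2Zn (6 equiv), CH2I2 (6 equiv), CH2Cl2, 0 °C → rt
Reagents that add atoms: diiodomethane ICI
Why: Furukawa–Simmons–Smith cyclopropanation of the electron-rich enol ether (preferred over the hindered trialkyl alkene) occurs anti to the pseudoaxial isobutyl group and anti to the C10 methyl, which sets C2 (and C1) with the future methyl carbon on the C6–H face.

**Step 7**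
Reactants: 18 (1′R,1R,2R,5R,10R)-1,2-methano-chroman
Product: 20 target (1′R,1R,2S,5R,10R), via oxocarbenium trifluoroacetate 19 (not isolated)
Conditions: Et3SiH (5 equiv), TFA (10 equiv), CH2Cl2, −20 → 0 °C
Reagents that add atoms: none
Why: Oxygen-assisted acid opening of the aryloxycyclopropane at the exocyclic C1–CH2 bond (protonation at CH2) gives the oxocarbenium ion bearing the angular methyl, and ionic hydrogenation delivers hydride to C1 on the face of that methyl, which is the only way to the cis-fused chroman and is also the open C6–H face.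

**Compound list**
1 | cyclopentanone | O=C1CCCC1 | starting material
2 | 2-isopropylacrolein (3-methyl-2-methylidenebutanal) | CC(C)C(=C)C=O | starting material
3 | lithium cyclopent-1-en-1-olate | [Li+].[O-]C1=CCCC1 | intermediate
4 | lithium 3-methyl-2-methylidene-1-(2-oxocyclopentyl)butan-1-olate (racemic diastereomer mixture, centres erased in step 1) | [Li+].[O-]C(C1CCCC1=O)C(=C)C(C)C | intermediate
5 | 3-methyl-2-methylidene-1-(2-oxocyclopentyl)butyl methanesulfonate (racemic diastereomer mixture) | CS(=O)(=O)OC(C1CCCC1=O)C(=C)C(C)C | intermediate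
6 | (E)-2-(3-methyl-2-methylidenebutylidene)cyclopentan-1-one | O=C1CCC/C1=C\C(=C)C(C)C | intermediate
7 | lithium (E)-5-(3-methyl-2-methylidenebutylidene)cyclopent-1-en-1-olate | [Li+].[O-]C1=CCC/C1=C\C(=C)C(C)C | intermediate
8 | (E)-5-(3-methyl-2-methylidenebutylidene)cyclopent-1-en-1-yl acetate | CC(=O)OC1=CCC/C1=C\C(=C)C(C)C | intermediate
9 | acrolein | C=CC=O | starting material
10 | (5S,10R)-10-formyl-7-isopropylspiro[4.5]deca-1,6-dien-1-yl acetate | CC(=O)OC1=CCC[C@@]12C=C(C(C)C)CC[C@H]2C=O | intermediate
11 | (E)-N-tosylhydrazone of 10 | CC(=O)OC1=CCC[C@@]12C=C(C(C)C)CC[C@H]2/C=N/NS(=O)(=O)c1ccc(C)cc1 | intermediate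
12 | (5R,10R)-7-isopropyl-10-methylspiro[4.5]deca-1,6-dien-1-yl acetate | CC(=O)OC1=CCC[C@@]12C=C(C(C)C)CC[C@H]2C | intermediate
13 | isovaleraldehyde | CC(C)CC=O | starting material
14 | 2,4,6-trihydroxyisophthalaldehyde | O=Cc1c(O)cc(O)c(C=O)c1O | starting material
15 | (E)-2,4-diformyl-3,5-dihydroxy-6-(3-methylbutylidene)cyclohexa-2,4-dien-1-one (o-quinone methide) | CC(C)C/C=C1/C(=O)C(C=O)=C(O)C(C=O)=C1O | intermediate
16 | (1′R,1R,2R,5R,10R)-1-acetoxychroman cycloadduct (ring O and C1′ on the C6–H face; OAc on C1 and H on C2 on the C10 face) | CC(C)C[C@H]1c2c(O)c(C=O)c(O)c(C=O)c2O[C@@]2(OC(C)=O)[C@@H]1CC[C@@]21C=C(C(C)C)CC[C@H]1C | intermediate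
17 | (1′R,5R,10R)-4H-chromene with C1=C2 enol ether | CC(C)C[C@H]1c2c(O)c(C=O)c(O)c(C=O)c2OC2=C1CC[C@@]21C=C(C(C)C)CC[C@H]1C | intermediate
18 | (1′R,1R,2R,5R,10R)-1,2-methano-chroman (cyclopropane CH2 on the C6–H face) | CC(C)C[C@H]1c2c(O)c(C=O)c(O)c(C=O)c2O[C@@]23C[C@@]31CC[C@@]21C=C(C(C)C)CC[C@H]1C | intermediate
19 | (1′S,2S,5R,10R)-2-methyl oxocarbenium trifluoroacetate (C1=O+) | CC(C)C[C@H]1c2c(O)c(C=O)c(O)c(C=O)c2[O+]=C2[C@@]1(C)CC[C@@]21C=C(C(C)C)CC[C@H]1C.[O-]C(=O)C(F)(F)F | intermediate
20 | CNP0121396.1, (1′R,1R,2S,5R,10R) | CC(C)C[C@H]1c2c(O)c(C=O)c(O)c(C=O)c2O[C@@H]2[C@@]1(C)CC[C@@]21C=C(C(C)C)CC[C@H]1C | target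

**Totals**
Total step count: 7. Longest linear sequence: 7 (steps 1 to 7 from cyclopentanone).

**Three steps most likely to fail**

Step 3 (the proposed new Diels–Alder). The inside CH2 on the diene terminus may make the cycloaddition too slow, or the triene may isomerise under the amine salt. The fallback sets out from 8 and uses a chiral Lewis-acid Diels–Alder, a known reaction type for unactivated acyclic dienes: oxazaborolidinium triflimide (Corey type, antipode chosen by the established model to give the same face) with 2,2,2-trifluoroethyl acrylate gives the endo (5S,10R)-trifluoroethyl ester F1. LiAlH4 reduces the ester and cleaves the enol acetate to an aluminium enolate that survives until work-up, giving the (5S,10R)-keto alcohol F2. Appel iodination (I2, PPh3, imidazole) gives the (5S,10R)-iodide F3, and Bu3SnH/AIBN gives the (5R,10R)-10-methyl ketone F4. Isopropenyl acetate with catalytic TsOH re-forms the enol acetate (only C2 can enolise), and the route is rejoined at 12.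

Step 5 (three-component hetero-Diels–Alder). The enol acetate may be too weak a partner, chromene 17 may add a second quinone methide, or C1′ may form as a mixture. The fallback sets out from 12 and reverses the polarity of the C1′–arene bond. MeLi (2 equiv) gives the lithium enolate F5, which adds to isovaleraldehyde 13 to give the aldol F6; TsOH dehydration gives the (E)-2-(3-methylbutylidene) ketone F7. Acid-catalysed Friedel–Crafts conjugate addition of 14 to this enone (TsOH, toluene, 80 °C), followed by cyclodehydration of the resulting hemiketal, gives the chromene. Any C1′ epimer is separated at this stage, and the route is rejoined at 17.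

Step 6 (cyclopropanation). The free phenols and chelated aldehydes may consume or divert the zinc carbenoid, and the tetrasubstituted aryl enol ether may be sluggish. The fallback sets out from 17 and masks the arene first: Ac2O/pyridine gives the chromene diacetate F8. Cyclopropanation with the more electrophilic Shi carbenoid (Et2Zn, TFA, CH2I2) gives the cyclopropane diacetate F9, with the same facial sense as in step 6. K2CO3 in MeOH removes both acetates, and the route is rejoined at 18.

**Further compounds**
F1 | step 3 | (5S,10R)-2,2,2-trifluoroethyl 1-acetoxy-7-isopropylspiro[4.5]deca-1,6-diene-10-carboxylate | CC(=O)OC1=CCC[C@@]12C=C(C(C)C)CC[C@H]2C(=O)OCC(F)(F)F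
F2 | step 3 | (5S,10R)-10-(hydroxymethyl)-7-isopropylspiro[4.5]dec-6-en-1-one | O=C1CCC[C@@]12C=C(C(C)C)CC[C@H]2CO
F3 | step 3 | (5S,10R)-10-(iodomethyl)-7-isopropylspiro[4.5]dec-6-en-1-one | O=C1CCC[C@@]12C=C(C(C)C)CC[C@H]2CI
F4 | step 3 | (5R,10R)-7-isopropyl-10-methylspiro[4.5]dec-6-en-1-one | O=C1CCC[C@@]12C=C(C(C)C)CC[C@H]2C
F5 | step 5 | lithium (5R,10R)-7-isopropyl-10-methylspiro[4.5]deca-1,6-dien-1-olate | [Li+].[O-]C1=CCC[C@@]12C=C(C(C)C)CC[C@H]2C
F6 | step 5 | (5R,10R)-2-(1-hydroxy-3-methylbutyl)-7-isopropyl-10-methylspiro[4.5]dec-6-en-1-one (mixture at the two new centres) | O=C1C(C(O)CC(C)C)CC[C@@]12C=C(C(C)C)CC[C@H]2C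
F7 | step 5 | (5R,10R,E)-7-isopropyl-10-methyl-2-(3-methylbutylidene)spiro[4.5]dec-6-en-1-one | O=C1/C(=C/CC(C)C)CC[C@@]12C=C(C(C)C)CC[C@H]2C
F8 | step 6 | 5,7-di-O-acetyl derivative of chromene 17 | CC(C)C[C@H]1c2c(OC(C)=O)c(C=O)c(OC(C)=O)c(C=O)c2OC2=C1CC[C@@]21C=C(C(C)C)CC[C@H]1C
F9 | step 6 | 5,7-di-O-acetyl derivative of cyclopropane 18 | CC(C)C[C@H]1c2c(OC(C)=O)c(C=O)c(OC(C)=O)c(C=O)c2O[C@@]23C[C@@]31CC[C@@]21C=C(C(C)C)CC[C@H]1C
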